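**Plan**

- Retrosynthesis: the diene is cut at C12–C13 (sp3–sp2 coupling) and at C11=C12 (methylenation). The C18–O, C6–O/C5–H and C8–O bonds are then removed back to a 5,8(17)-dienoic acid. Last, C9–C10 is cut by a retro-[3,3] shift that restores the C6–O bond of a δ-lactone.
- Enabling feature: C9 and the quaternary C10 are neighbours in ring B (C5–C10), and C10 is related to the oxygen-bearing C6 by allylic transposition through C5. The ring oxygen of a lactone sitting on a ring-A C5=C10 alkene can therefore be exchanged for the C9–C10 bond.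
- Forward: ring A is bought (β-cyclocitral) and the δ-lactone is built on it from a diketene-derived allylsilane. Ring B closes in the Ireland–Claisen ring contraction. The core is then oxygenated at C8, C6 and C18, and C11 is extended to the 2-substituted butadiene at the end.
- Stereochemistry: lactone C6 comes from an oxazaborolidine reduction, C10 from chirality transfer out of C6 in a boat transition state, and C9 from kinetic enolate protonation. C8 comes from hydroxyl-directed epoxidation and hydride opening, C5/C6 from hydroboration anti to C20, and C4 from C6–O-directed oxidation of the equatorial methyl C18.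

Key step: step 7

Remark: labdane numbering is used for all intermediates (decalin C1–C10, C11 on C9, C17 on C8, C20 on C10; the oxidised equatorial C4 carbon is C18, the axial methyl C19). The target is (4S,5S,6R,8S,9S,10R), and chloroprene is taken as the commercial stabilised solution.

**Route**

Step 1
Reactants: 1 diketene (4-methylideneoxetan-2-one); 2 (trimethylsilyl)methylmagnesium chloride
Product: 3 3-[(trimethylsilyl)methyl]but-3-enoic acid
Conditions: NiCl2 (cat.), THF, 0 °C to rt; cold dilute HCl work-up
Reagents that add atoms: none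
Why: Nickel-catalysed cross-coupling of a Grignard reagent at the vinylic C–O bond of diketene (opening of the enol lactone) is a known entry to 3-substituted but-3-enoic acids and gives the allylsilane and the carboxyl group in one operation.

Step 2
Reactants: 3 3-[(trimethylsilyl)methyl]but-3-enoic acid
Product: 4 methyl 3-[(trimethylsilyl)methyl]but-3-enoate
Conditions: MeI, K2CO3, DMF, rt
Reagents that add atoms: iodomethane, CI
Why: Carboxylate O-alkylation (SN2) under non-acidic conditions masks the acid for the Lewis-acid step without protodesilylating the allylsilane.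

Step 3
Reactants: 4 methyl 3-[(trimethylsilyl)methyl]but-3-enoate; 5 β-cyclocitral
Product: 6 methyl 5-hydroxy-3-methylidene-5-(2,6,6-trimethylcyclohex-1-en-1-yl)pentanoate (racemic)
Conditions: TiCl4, CH2Cl2, −78 °C; cold aq. NaHCO3 quench
Reagents that add atoms: none
Why: Hosomi–Sakurai allylation, in which the TiCl4-activated aldehyde is attacked in a 1,2-sense by the γ-carbon of the allylsilane and loss of silicon leaves the 1,1-disubstituted alkene (future C8=C17); the carbinol is racemic and is corrected in steps 4 and 5.

Step 4
Reactants: 6 racemic δ-hydroxy ester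
Product: 7 methyl 3-methylidene-5-oxo-5-(2,6,6-trimethylcyclohex-1-en-1-yl)pentanoate
Conditions: Dess–Martin periodinane, NaHCO3, CH2Cl2, 0 °C to rt
Reagents that add atoms: none
Why: Dess–Martin oxidation of the secondary allylic alcohol under buffered, non-basic conditions should give the β,γ-unsaturated ketone without moving the exocyclic alkene into conjugation.

Step 5
Reactants: 7 keto ester
Product: 8 methyl (5R)-5-hydroxy-3-methylidene-5-(2,6,6-trimethylcyclohex-1-en-1-yl)pentanoate
Conditions: (S)-2-methyl-CBS-oxazaborolidine (cat.), catecholborane, toluene, −78 to −30 °C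
Reagents that add atoms: none
Why: Corey–Bakshi–Shibata reduction, in which the ketone binds the oxazaborolidine with the bulky trimethylcyclohexenyl group away from the B-methyl so that hydride enters one face and sets (R) at the future C6, while catecholborane leaves the ester and the 1,1-disubstituted alkene untouched.

Step 6
Reactants: 8 (5R)-hydroxy ester
Product: 10 (6R)-4-methylidene-6-(2,6,6-trimethylcyclohex-1-en-1-yl)oxan-2-one, via hydroxy acid 9 (not isolated)
Conditions: LiOH, THF/H2O, 0 °C; 1 M HCl to pH 4; then EDC·HCl, DMAP, CH2Cl2, rt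
Reagents that add atoms: lithium hydroxide, [Li+].[OH-] (oxygen of the carboxyl group of 9, scrambled with the original carbonyl oxygen before ring closure)
Why: Saponification followed by carbodiimide (Steglich-type) lactonisation closes the six-membered ring at the carboxyl carbon, so the C6–O bond and its (R) configuration are untouched and neither strong acid (allylic ionisation) nor alkoxide (alkene migration) is present during closure.

Step 7
Reactants: 10 (6R)-δ-lactone
Product: 13 (9S,10S)-dienoic acid (1S,8aS)-5,5,8a-trimethyl-2-methylidene-1,2,3,5,6,7,8,8a-octahydronaphthalene-1-carboxylic acid, via silyl ketene acetal 11 (not isolated), via trimethylsilyl ester 12 (not isolated)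
Conditions: LiN(i-Pr)2, Me3SiCl/Et3N (internal quench), THF, −78 °C; then toluene, 100 °C; 1 M HCl, THF, rt
Reagents that add atoms: chlorotrimethylsilane, C[Si](C)(C)Cl (silyl group of 11 and 12 only; absent from 13)
Why: LiN(i-Pr)2 removes a C9 hydrogen that is both α to the lactone carbonyl and allylic to C8=C17, Me3SiCl traps the enolate on oxygen, and silyl ketene acetal 11 then undergoes a concerted suprafacial [3,3] shift in which C9–C10 forms, C6–O breaks and the ring-A alkene moves to C5=C6, leaving silyl ester 12, which is hydrolysed on work-up. The closest known reaction type is the Ireland–Claisen rearrangement of silyl ketene acetals of 6-alkenyl δ-lactones (Claisen ring contraction to cyclohexenecarboxylic acids). Ring B (C5–C6–C7–C8–C9–C10) closes by this sigmatropic ring contraction rather than by a polar cyclisation: C6, C7, C8 and C9 of the lactone become ring-B carbons, and because the C7–C8 tether links C9 to C6 only a boat-like transition state is attainable. C10 is controlled by the C6 stereocentre, since C9 must bond to the alkene face from which the C6–O bond departs, so (6R) is relayed to (10S); C9 is controlled by the boat geometry, which places the carboxyl trans to the C10 methyl (9S), the epimer that step 9 inverts. The step needs O-silylation at C9 without migration of the exocyclic alkene into conjugation or self-condensation of the lactone enolate, which the internal silyl chloride quench at −78 °C and the high acidity of the C9 hydrogens should secure, and it needs the conformer with C7 turned toward C20 and H6 toward the gem-dimethyl carbon, which lies close to the ground state of this tetrasubstituted allylic system.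

Step 8
Reactants: 13 (9S,10S)-dienoic acid
Product: 14 methyl ester of 13, (9S,10S), ester trans to C20
Conditions: Me3SiCHN2, MeOH/toluene, 0 °C
Reagents that add atoms: (trimethylsilyl)diazomethane, C[Si](C)(C)C=[N+]=[N-] (supplies the ester methyl carbon)
Why: Esterification with (trimethylsilyl)diazomethane is neutral, so the β,γ-unsaturated acid should give its methyl ester without migration of the C8=C17 alkene.

Step 9
Reactants: 14 (9S,10S)-methyl ester
Product: 16 (9R,10S)-methyl ester (C9 epimer of 14; ester cis to C20), via lithium enolate 15 (not isolated)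
Conditions: LiN(i-Pr)2, THF, −78 to −30 °C; then AcOH, THF, −78 °C
Reagents that add atoms: lithium diisopropylamide, [Li+].CC(C)[N-]C(C)C (lithium of 15 only)
Why: Kinetic α-protonation of the lithium dienolate (deconjugative protonation) returns the β,γ-unsaturated ester, and the proton should enter C9 on the face opposite the C10 methyl (C20), the more nearly perpendicular substituent on C10, so the ester ends cis to C20; the cold irreversible quench prevents re-equilibration to the axial epimer or to the conjugated ester.

Step 10
Reactants: 16 (9R,10S)-methyl ester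
Product: 17 [(1R,8aS)-5,5,8a-trimethyl-2-methylidene-1,2,3,5,6,7,8,8a-octahydronaphthalen-1-yl]methanol (C11 alcohol; C5=C6 and C8=C17 retained)
Conditions: LiAlH4, THF, 0 °C
Reagents that add atoms: none
Why: LiAlH4 reduction of the ester gives the primary C11 alcohol, a homoallylic alcohol that directs step 11, without touching a stereocentre.

Step 11
Reactants: 17 C11 alcohol
Product: 18 8,17-epoxide of 17 (spiro-oxirane, oxygen on the face opposite C20)
Conditions: VO(acac)2 (cat.), t-BuOOH, CH2Cl2, 0 °C to rt
Reagents that add atoms: tert-butyl hydroperoxide, CC(C)(C)OO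
Why: Vanadium-catalysed hydroxyl-directed epoxidation of a homoallylic alcohol selects C8=C17 over the hindered and more remote C5=C6 alkene and should deliver oxygen anti to C20, because the vanadate rotamer that reaches the other face suffers a syn-pentane clash with C20 and the intrinsic steric bias of 8(17)-methylene decalins points the same way.

Step 12
Reactants: 18 epoxy alcohol
Product: 19 8,11-diol (tertiary 8-OH trans to C20 and to the C9 hydroxymethyl group; new C17 methyl; C5=C6 retained)
Conditions: LiAlH4, THF, rt to reflux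
Reagents that add atoms: none
Why: Hydride opening (SN2) of the 1,1-disubstituted spiro-epoxide at its CH2 terminus creates the C17 methyl and leaves the tertiary C8–O bond, and hence the configuration set in step 11, intact.

Step 13
Reactants: 19 8,11-diol
Product: 20 8,11-O-isopropylidene acetal of 19 (1,3-dioxane)
Conditions: 2-methoxypropene, PPTS (cat.), CH2Cl2, 0 °C to rt
Reagents that add atoms: 2-methoxypropene, COC(C)=C
Why: Kinetic ketalisation of the 1,3-diol gives the six-membered acetonide, which masks both hydroxyls for the borane and silane steps.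

Step 14
Reactants: 20 acetonide
Product: 22 6-hydroxy acetonide (trans-decalin; H5 and equatorial 6-OH both on the face opposite C20), via C6 alkylborane 21 (not isolated)
Conditions: BH3·THF, THF, 0 °C to rt; then NaOH (aq), H2O2, 0 °C to rt
Reagents that add atoms: borane–tetrahydrofuran, B.C1CCOC1 (boron of 21 only); hydrogen peroxide, OO (the C6 oxygen)
Why: Brown hydroboration–oxidation, in which BH3 adds syn with boron on the less substituted C6 and hydrogen on C5 from the face opposite the axial C20 and C19 methyls, giving the trans ring fusion, and oxidation with retention gives the equatorial 6-OH cis to H5.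

Step 15
Reactants: 22 6-hydroxy acetonide
Product: 25 6,18-diol acetonide (C18 hydroxymethyl equatorial on C4, cis to H5 and to 6-OH), via hydrosilyl ether 23 (not isolated), via oxasilinane 24 (not isolated)
Conditions: Et2SiH2, [Ir(cod)OMe]2 (cat.), THF, rt; then [Rh(cod)Cl]2 (cat.), Xantphos, norbornene, THF, 100 °C; then H2O2, KHCO3, THF/MeOH, 50 °C
Reagents that add atoms: diethylsilane, CC[SiH2]CC (silicon of 23 and 24 only); hydrogen peroxide, OO (the C18 oxygen)
Why: Dehydrogenative formation of the diethyl(hydrido)silyl ether, rhodium-catalysed intramolecular δ-C–H silylation and Tamao–Fleming oxidation convert the alcohol into a 1,4-diol; the equatorial 6-O and the equatorial C4 methyl are peri to each other, no γ C–H exists (C4, C8 and C10 are quaternary) and the axial methyl C19 is out of reach, so a chair oxasilinane can close only onto C18, which fixes C4.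

Step 16
Reactants: 25 6,18-diol acetonide
Product: 26 18-O-tert-butyldiphenylsilyl ether of 25
Conditions: TBDPSCl, imidazole, DMF, rt
Reagents that add atoms: tert-butyl(chloro)diphenylsilane, CC(C)(C)[Si](Cl)(c1ccccc1)c1ccccc1
Why: Silylation of the primary C18 hydroxyl with the bulky silyl chloride is selective over the hindered secondary 6-OH and gives an ether that survives the acid of step 18.

Step 17
Reactants: 26 18-O-silyl ether
Product: 27 6-O-acetyl-18-O-tert-butyldiphenylsilyl acetonide
Conditions: Ac2O, DMAP, Et3N, CH2Cl2, rt to 40 °C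
Reagents that add atoms: acetic anhydride, CC(=O)OC(C)=O
Why: DMAP-catalysed acylation of the only free hydroxyl installs the C6 acetate with no competing site.

Step 18
Reactants: 27 acetate acetonide
Product: 28 6-O-acetyl-18-O-tert-butyldiphenylsilyl 8,11-diol
Conditions: PPTS, MeOH, rt to 40 °C
Reagents that add atoms: none
Why: Acid-catalysed transketalisation in methanol removes the strained tetrasubstituted dioxane, while the silyl ether and the hindered acetate are stable to PPTS.

Step 19
Reactants: 28 8,11-diol
Product: 29 C11 aldehyde (8-hydroxy; 6-O-acetyl; 18-O-silyl), used crude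
Conditions: Dess–Martin periodinane, NaHCO3, CH2Cl2, 0 °C
Reagents that add atoms: none
Why: Dess–Martin oxidation converts the primary C11 alcohol to the aldehyde under buffered conditions; the tertiary 8-OH cannot be oxidised and the absence of base avoids retro-aldol cleavage and C9 epimerisation.

Step 20
Reactants: 29 β-hydroxy aldehyde
Product: 30 9-vinyl compound (C11=C12; 8-hydroxy; 6-O-acetyl; 18-O-silyl)
Conditions: Zn, CH2Br2, TiCl4, THF/CH2Cl2, 0 °C to rt
Reagents that add atoms: dibromomethane, BrCBr
Why: Takai–Lombardo methylenation is non-basic, so the β-hydroxy aldehyde should give the vinyl group without the retro-aldol reaction, elimination, C9 epimerisation or attack on the acetate that a phosphorus ylide would risk.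

Step 21
Reactants: 30 9-vinyl compound; 31 2-chlorobuta-1,3-diene (chloroprene)
Product: 33 18-O-tert-butyldiphenylsilyl ether of the target (full 13(16),14-diene side chain), via B-alkyl-9-BBN adduct 32 (not isolated)
Conditions: 9-BBN, THF, 0 °C to rt; then 31, Pd(OAc)2 (cat.), SPhos, K3PO4 (aq), THF, 50 °C, sealed vessel
Reagents that add atoms: 9-borabicyclo[3.3.1]nonane, B1C2CCCC1CCC2 (boron group of 32 only)
Why: Anti-Markovnikov hydroboration of the monosubstituted alkene with 9-BBN followed by B-alkyl Suzuki–Miyaura coupling with the alkenyl chloride joins C12 to C13 and gives the 2-substituted buta-1,3-diene directly, and the mild phosphate base leaves the acetate in place.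

Step 22
Reactants: 33 silyl-protected target
Product: 34 target, (4S,5S,6R,8S,9S,10R)-6-acetoxylabda-13(16),14-diene-8,18-diol
Conditions: HF·pyridine, pyridine, THF, 0 °C to rt
Reagents that add atoms: none
Why: Fluoride-mediated desilylation under acidic, non-basic conditions frees the C18 hydroxyl without acetyl migration from O6 to O18 and without harming the diene or the tertiary alcohol.

**Compound list**

1 | diketene | C=C1CC(=O)O1 | starting material
2 | (trimethylsilyl)methylmagnesium chloride | C[Si](C)(C)C[Mg]Cl | starting material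
3 | 3-[(trimethylsilyl)methyl]but-3-enoic acid | C=C(C[Si](C)(C)C)CC(=O)O | intermediate
4 | methyl 3-[(trimethylsilyl)methyl]but-3-enoate | C=C(C[Si](C)(C)C)CC(=O)OC | intermediate
5 | β-cyclocitral | CC1=C(C=O)C(C)(C)CCC1 | starting material
6 | methyl 5-hydroxy-3-methylidene-5-(2,6,6-trimethylcyclohex-1-en-1-yl)pentanoate, racemic | C=C(CC(=O)OC)CC(O)C1=C(C)CCCC1(C)C | intermediate
7 | methyl 3-methylidene-5-oxo-5-(2,6,6-trimethylcyclohex-1-en-1-yl)pentanoate | C=C(CC(=O)OC)CC(=O)C1=C(C)CCCC1(C)C | intermediate
8 | methyl (5R)-5-hydroxy-3-methylidene-5-(2,6,6-trimethylcyclohex-1-en-1-yl)pentanoate | C=C(CC(=O)OC)C[C@@H](O)C1=C(C)CCCC1(C)C | intermediate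
9 | (5R)-5-hydroxy-3-methylidene-5-(2,6,6-trimethylcyclohex-1-en-1-yl)pentanoic acid (not isolated) | C=C(CC(=O)O)C[C@@H](O)C1=C(C)CCCC1(C)C | intermediate
10 | (6R)-4-methylidene-6-(2,6,6-trimethylcyclohex-1-en-1-yl)oxan-2-one | C=C1CC(=O)O[C@H](C1)C2=C(C)CCCC2(C)C | intermediate
11 | (2R)-4-methylidene-2-(2,6,6-trimethylcyclohex-1-en-1-yl)-6-(trimethylsilyloxy)-3,4-dihydro-2H-pyran (not isolated) | C=C1C=C(O[Si](C)(C)C)O[C@H](C1)C2=C(C)CCCC2(C)C | intermediate
12 | trimethylsilyl ester of 13 (not isolated) | C[Si](C)(C)OC(=O)[C@@H]1[C@]2(C)CCCC(C)(C)C2=CCC1=C | intermediate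
13 | (1S,8aS)-5,5,8a-trimethyl-2-methylidene-1,2,3,5,6,7,8,8a-octahydronaphthalene-1-carboxylic acid; (9S,10S), carboxyl trans to C20 | OC(=O)[C@@H]1[C@]2(C)CCCC(C)(C)C2=CCC1=C | intermediate
14 | methyl ester of 13, (9S,10S) | COC(=O)[C@@H]1[C@]2(C)CCCC(C)(C)C2=CCC1=C | intermediate
15 | lithium dienolate of 14 (enolate geometry not assigned; not isolated) | COC(O[Li])=C1C(=C)CC=C2C(C)(C)CCC[C@@]12C | intermediate
16 | (9R,10S)-methyl ester, C9 epimer of 14, ester cis to C20 | COC(=O)[C@H]1[C@]2(C)CCCC(C)(C)C2=CCC1=C | intermediate
17 | [(1R,8aS)-5,5,8a-trimethyl-2-methylidene-1,2,3,5,6,7,8,8a-octahydronaphthalen-1-yl]methanol | OC[C@H]1[C@]2(C)CCCC(C)(C)C2=CCC1=C | intermediate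
18 | 8,17-epoxide of 17, oxygen anti to C20 | OC[C@H]1[C@]2(C)CCCC(C)(C)C2=CC[C@@]13CO3 | intermediate
19 | 5-ene-8,11-diol, 8-OH anti to C20, C17 methyl | OC[C@H]1[C@]2(C)CCCC(C)(C)C2=CC[C@]1(C)O | intermediate
20 | 8,11-O-isopropylidene acetal of 19 | CC1(C)OC[C@H]2[C@]3(C)CCCC(C)(C)C3=CC[C@]2(C)O1 | intermediate
21 | C6 alkylborane of 20, boron and H5 anti to C20 (not isolated) | CC1(C)OC[C@H]2[C@]3(C)CCCC(C)(C)[C@H]3[C@H](B)C[C@]2(C)O1 | intermediate
22 | 6-hydroxy acetonide, trans-decalin, equatorial 6-OH cis to H5 | CC1(C)OC[C@H]2[C@]3(C)CCCC(C)(C)[C@H]3[C@H](O)C[C@]2(C)O1 | intermediate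
23 | 6-O-diethyl(hydrido)silyl ether of 22 (not isolated) | CC1(C)OC[C@H]2[C@]3(C)CCCC(C)(C)[C@H]3[C@H](O[SiH](CC)CC)C[C@]2(C)O1 | intermediate
24 | oxasilinane O6–SiEt2–C18 (not isolated) | CC1(C)OC[C@H]2[C@]3(C)CCC[C@]4(C)C[Si](CC)(CC)O[C@H](C[C@]2(C)O1)[C@@H]34 | intermediate
25 | 6,18-diol acetonide | CC1(C)OC[C@H]2[C@]3(C)CCC[C@](C)(CO)[C@H]3[C@H](O)C[C@]2(C)O1 | intermediate
26 | 18-O-tert-butyldiphenylsilyl ether of 25 | CC1(C)OC[C@H]2[C@]3(C)CCC[C@](C)(CO[Si](c4ccccc4)(c4ccccc4)C(C)(C)C)[C@H]3[C@H](O)C[C@]2(C)O1 | intermediate
27 | 6-O-acetyl-18-O-tert-butyldiphenylsilyl acetonide | CC1(C)OC[C@H]2[C@]3(C)CCC[C@](C)(CO[Si](c4ccccc4)(c4ccccc4)C(C)(C)C)[C@H]3[C@H](OC(C)=O)C[C@]2(C)O1 | intermediate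
28 | 6-O-acetyl-18-O-tert-butyldiphenylsilyl 8,11-diol | OC[C@H]1[C@]2(C)CCC[C@](C)(CO[Si](c3ccccc3)(c3ccccc3)C(C)(C)C)[C@H]2[C@H](OC(C)=O)C[C@]1(C)O | intermediate
29 | C11 aldehyde of 28 (8-hydroxy) | O=C[C@H]1[C@]2(C)CCC[C@](C)(CO[Si](c3ccccc3)(c3ccccc3)C(C)(C)C)[C@H]2[C@H](OC(C)=O)C[C@]1(C)O | intermediate
30 | 9-vinyl compound (C11=C12) | C=C[C@H]1[C@]2(C)CCC[C@](C)(CO[Si](c3ccccc3)(c3ccccc3)C(C)(C)C)[C@H]2[C@H](OC(C)=O)C[C@]1(C)O | intermediate
31 | 2-chlorobuta-1,3-diene (chloroprene) | C=CC(Cl)=C | starting material
32 | B-(C12-alkyl)-9-borabicyclo[3.3.1]nonane from 30 (not isolated) | B1(CC[C@H]2[C@]3(C)CCC[C@](C)(CO[Si](c4ccccc4)(c4ccccc4)C(C)(C)C)[C@H]3[C@H](OC(C)=O)C[C@]2(C)O)C2CCCC1CCC2 | intermediate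
33 | 18-O-tert-butyldiphenylsilyl ether of the target | C=CC(=C)CC[C@H]1[C@]2(C)CCC[C@](C)(CO[Si](c3ccccc3)(c3ccccc3)C(C)(C)C)[C@H]2[C@H](OC(C)=O)C[C@]1(C)O | intermediate
34 | (4S,5S,6R,8S,9S,10R)-6-acetoxylabda-13(16),14-diene-8,18-diol (CNP0312185.1) | C=CC(=C)CC[C@H]1[C@]2(C)CCC[C@](C)(CO)[C@H]2[C@H](OC(C)=O)C[C@]1(C)O | target

**Totals and risks**

Total step count: 22. Longest linear sequence: 22 steps (from diketene 1; β-cyclocitral 5 enters at step 3, chloroprene 31 at step 21).

The three steps most likely to fail:

Step 15. The rhodium catalyst may fail to cleave the neopentyl C18–H bond beside the ring fusion, or the hydrosilyl ether may redistribute or couple intermolecularly before it cyclises. The fallback keeps the C6-oxygen-directed idea but uses an alkoxy radical. It sets out from 22. Nitrosyl chloride in pyridine should give the C6 nitrite ester F1. Photolysis in benzene (Barton nitrite reaction, 1,5-hydrogen abstraction from the peri C18 methyl) followed by warming in 2-propanol should give the 18-oxime F2. TiCl3 in NH4OAc-buffered aqueous THF should remove the oxime, and the hydroxy aldehyde closes to the 6,18-lactol F3. NaBH4 in methanol should reduce F3 to the diol, and the route is rejoined at 25.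

Step 20. The β-hydroxy aldehyde may undergo retro-aldol cleavage or dehydration on the Lewis-acidic titanium–zinc reagent, or the free tertiary hydroxyl may consume the reagent so that methylenation stalls. The fallback masks the hydroxyl and uses a phosphorus ylide. It sets out from 28. Et3SiOTf and 2,6-lutidine should give the 8,11-bis(triethylsilyl) ether F4. Swern conditions should oxidise the primary silyl ether directly to the 8-silyloxy aldehyde F5. Wittig methylenation (Ph3PCH3Br, KOt-Bu, THF, 0 °C) should give the 8-O-triethylsilyl vinyl compound F6. Brief HF·pyridine at 0 °C should remove the triethylsilyl group, and the route is rejoined at 30.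

Step 21. Oxidative addition to the alkenyl chloride may be slow, and the diene partner may polymerise or the alkylborane may be lost by protodeboronation before coupling. The fallback builds the diene by ene–yne metathesis instead of cross-coupling. It sets out from 29. A Wittig reaction with (triphenylphosphoranylidene)acetaldehyde should give the (E)-enal F7. Hydrogenation over Pd/C in ethyl acetate should saturate C11=C12 to the aldehyde F8. The Ohira–Bestmann reagent (K2CO3, MeOH, 0 °C) should give the terminal alkyne F9, with re-acetylation by Ac2O/DMAP if the C6 acetate is partly lost. Ethylene with the second-generation Grubbs catalyst, (H2IMes)(PCy3)Cl2Ru=CHPh, should then convert the alkyne into the 2-substituted butadiene, and the route is rejoined at 33.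

**Further compounds**

F1 | step 15 | C6 nitrite ester of 22 | CC1(C)OC[C@H]2[C@]3(C)CCCC(C)(C)[C@H]3[C@H](ON=O)C[C@]2(C)O1
F2 | step 15 | 18-oxime of the 6-hydroxy acetonide (oxime geometry not assigned) | CC1(C)OC[C@H]2[C@]3(C)CCC[C@](C)(C=NO)[C@H]3[C@H](O)C[C@]2(C)O1
F3 | step 15 | 6,18-lactol acetonide (mixture at the lactol carbon) | CC1(C)OC[C@H]2[C@]3(C)CCC[C@]4(C)C(O)O[C@H](C[C@]2(C)O1)[C@@H]34
F4 | step 20 | 8,11-bis(triethylsilyl) ether of 28 | CC[Si](CC)(CC)OC[C@H]1[C@]2(C)CCC[C@](C)(CO[Si](c3ccccc3)(c3ccccc3)C(C)(C)C)[C@H]2[C@H](OC(C)=O)C[C@]1(C)O[Si](CC)(CC)CC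
F5 | step 20 | 8-O-triethylsilyl C11 aldehyde | O=C[C@H]1[C@]2(C)CCC[C@](C)(CO[Si](c3ccccc3)(c3ccccc3)C(C)(C)C)[C@H]2[C@H](OC(C)=O)C[C@]1(C)O[Si](CC)(CC)CC
F6 | step 20 | 8-O-triethylsilyl ether of 30 | C=C[C@H]1[C@]2(C)CCC[C@](C)(CO[Si](c3ccccc3)(c3ccccc3)C(C)(C)C)[C@H]2[C@H](OC(C)=O)C[C@]1(C)O[Si](CC)(CC)CC
F7 | step 21 | (E)-C11=C12 enal (C13 aldehyde) | O=C/C=C/[C@H]1[C@]2(C)CCC[C@](C)(CO[Si](c3ccccc3)(c3ccccc3)C(C)(C)C)[C@H]2[C@H](OC(C)=O)C[C@]1(C)O
F8 | step 21 | saturated C13 aldehyde | O=CCC[C@H]1[C@]2(C)CCC[C@](C)(CO[Si](c3ccccc3)(c3ccccc3)C(C)(C)C)[C@H]2[C@H](OC(C)=O)C[C@]1(C)O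
F9 | step 21 | terminal alkyne (C13≡C14) | C#CCC[C@H]1[C@]2(C)CCC[C@](C)(CO[Si](c3ccccc3)(c3ccccc3)C(C)(C)C)[C@H]2[C@H](OC(C)=O)C[C@]1(C)O
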